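## Retrosynthetic overview

1. Target 32 ⇐ tert‑butyl ester 31 ⇐ Yamaguchi esterification of C4‑alcohol 29 with dienoic acid 28; 28 comes from (R)‑2‑methylbutanoic acid by Wittig then Horner–Wadsworth–Emmons olefination.
2. 29 ⇐ hydrindenone 15 by C1 alkylation with 2‑(chloromethyl)allyl chloride (later oxidised to the enal) and γ‑hydroxylation at C4 through the silyl dienol ether.
3. 15 ⇐ 1,4‑diketone 14 (aldol condensation closes the five‑membered ring last) ⇐ cyclohexanone 13 (Wacker) ⇐ chloro ketone 12 (enolate alkylation closes the six‑membered ring first).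
4. 12 ⇐ allylic ester 8 by Ireland–Claisen [3,3] rearrangement, which forms the C7–C7a bond and sets the quaternary carbon and the carboxyl‑bearing carbon together.
5. 8 ⇐ methyl (R)‑lactate (supplies C1–C3 and all core chirality) + keto ylide 3 + 4‑chlorobutanoyl chloride.

Assumption: the side‑chain centre is (6R) as encoded in the given SMILES, so (R)‑2‑methylbutanoic acid is used; it and methyl (R)‑lactate are taken as catalogue chiral materials.
Core atoms are numbered as in indene (C1, C2, C3, C3a, C4–C7, C7a).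

## Route

Step 1
Reactants: 1 methyl (2R)-2-hydroxypropanoate
Product: 2 methyl (2R)-2-[(tert-butyldimethylsilyl)oxy]propanoate
Conditions: TBSCl, imidazole, DMF, 0 °C → rt
Reagents that add atoms: tert-butyldimethylsilyl chloride, CC(C)(C)[Si](C)(C)Cl
Why: Standard O‑silylation of the secondary alcohol protects it for the reduction without touching the stereocentre.

Step 2
Reactants: 2 methyl (2R)-2-[(tert-butyldimethylsilyl)oxy]propanoate; 3 3-(triphenyl-λ5-phosphanylidene)butan-2-one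
Product: 5 (3E,5R)-5-[(tert-butyldimethylsilyl)oxy]-3-methylhex-3-en-2-one, via aldehyde 4 (not isolated)
Conditions: i-Bu2AlH (1.05 equiv), CH2Cl2, −78 °C; MeOH quench; then 3, CH2Cl2, 40 °C
Reagents that add atoms: none
Why: Ester half‑reduction followed by Wittig olefination with the stabilised keto ylide gives the (E)‑trisubstituted enone, and the α‑silyloxy aldehyde is used crude so the lactate centre is not epimerised.

Step 3
Reactants: 5 (3E,5R)-5-[(tert-butyldimethylsilyl)oxy]-3-methylhex-3-en-2-one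
Product: 6 (3E,5R)-5-hydroxy-3-methylhex-3-en-2-one
Conditions: HF·pyridine, THF, 0 °C → rt
Reagents that add atoms: none
Why: Fluoride desilylation under mildly acidic conditions frees the allylic alcohol without E/Z isomerisation or cyclisation of the γ‑hydroxy enone.

Step 4
Reactants: 6 (3E,5R)-5-hydroxy-3-methylhex-3-en-2-one; 7 4-chlorobutanoyl chloride
Product: 8 (2R,3E)-4-methyl-5-oxohex-3-en-2-yl 4-chlorobutanoate
Conditions: pyridine, DMAP (cat.), CH2Cl2, 0 °C
Reagents that add atoms: none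
Why: DMAP‑catalysed acylation of the secondary alcohol proceeds with retention and gives the allyl ester needed for the rearrangement.

Step 5
Reactants: 8 (2R,3E)-4-methyl-5-oxohex-3-en-2-yl 4-chlorobutanoate
Product: 11 (2R,3S,4E)-3-acetyl-2-(2-chloroethyl)-3-methylhex-4-enoic acid, via bis-silyl ketene acetal 9 (not isolated), via bis-silyl rearranged ester 10 (not isolated)
Conditions: LiN(i-Pr)2 (2.3 equiv), THF–DMPU (4:1), −78 °C; Me3SiCl–Et3N; −78 → 55 °C; then 1 M HCl
Reagents that add atoms: none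
Why: Ireland–Claisen [3,3]‑sigmatropic rearrangement: the methyl ketone is held as its silyl enol ether, the ester gives the (Z)‑silyl ketene acetal in THF–DMPU, and a chair transition state with the carbinol methyl equatorial transfers the (R)‑C–O centre to the new C–C bond, setting (3S) at the quaternary carbon and (2R) next to it and leaving an (E)‑propenyl group.

Step 6
Reactants: 11 (2R,3S,4E)-3-acetyl-2-(2-chloroethyl)-3-methylhex-4-enoic acid
Product: 12 tert-butyl (2R,3S,4E)-3-acetyl-2-(2-chloroethyl)-3-methylhex-4-enoate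
Conditions: tert-butyl 2,2,2-trichloroacetimidate, BF3·OEt2 (cat.), CH2Cl2–cyclohexane, rt
Reagents that add atoms: tert-butyl 2,2,2-trichloroacetimidate, CC(C)(C)OC(=N)C(Cl)(Cl)Cl
Why: Acid‑catalysed imidate esterification installs a bulky ester that resists attack by the ketone enolate in step 7 and is removable by acid at the end.

Step 7
Reactants: 12 tert-butyl (2R,3S,4E)-3-acetyl-2-(2-chloroethyl)-3-methylhex-4-enoate
Product: 13 tert-butyl (1R,2S)-2-methyl-3-oxo-2-[(1E)-prop-1-en-1-yl]cyclohexane-1-carboxylate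
Conditions: KN(SiMe3)2 (1.1 equiv), THF, −78 °C → rt
Reagents that add atoms: none
Why: Intramolecular enolate C‑alkylation (6‑exo‑tet) closes the cyclohexanone because the acetyl methyl is the only enolisable ketone position and is more acidic than the hindered ester α‑hydrogen; no stereocentre is touched.

Step 8
Reactants: 13 tert-butyl (1R,2S)-2-methyl-3-oxo-2-[(1E)-prop-1-en-1-yl]cyclohexane-1-carboxylate
Product: 14 tert-butyl (1R,2S)-2-methyl-3-oxo-2-(2-oxopropyl)cyclohexane-1-carboxylate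
Conditions: PdCl2 (10 mol %), CuCl (1 equiv), O2 (1 atm), DMF–H2O (7:1), 50 °C
Reagents that add atoms: water, O
Why: Tsuji–Wacker oxidation places the oxygen on the alkene carbon remote from the quaternary centre (γ to the ring carbonyl, the usual outcome for β,γ‑unsaturated ketones), giving the 1,4‑diketone.

Step 9
Reactants: 14 tert-butyl (1R,2S)-2-methyl-3-oxo-2-(2-oxopropyl)cyclohexane-1-carboxylate
Product: 15 tert-butyl (7R,7aS)-7a-methyl-2-oxo-2,4,5,6,7,7a-hexahydro-1H-indene-7-carboxylate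
Conditions: KOH, MeOH, rt
Reagents that add atoms: none
Why: Intramolecular aldol condensation of the methyl ketone onto the ring ketone is the only closure that can dehydrate, giving the fused cyclopentenone with the C3=C3a enone.

Step 10
Reactants: 15 tert-butyl (7R,7aS)-7a-methyl-2-oxo-2,4,5,6,7,7a-hexahydro-1H-indene-7-carboxylate; 16 3-chloro-2-(chloromethyl)prop-1-ene
Product: 18 tert-butyl (1R,7R,7aS)-1-[2-(chloromethyl)prop-2-en-1-yl]-7a-methyl-2-oxo-2,4,5,6,7,7a-hexahydro-1H-indene-7-carboxylate, via C1 epimer 17 (not isolated)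
Conditions: LiN(i-Pr)2 (1.05 equiv), THF, −78 °C; 16 (5 equiv), DMPU, −78 → 0 °C; then DBU (0.3 equiv), toluene, rt
Reagents that add atoms: none
Why: Kinetic α′‑deprotonation of the enone and SN2 alkylation with excess allylic dichloride give both C1 epimers, and DBU equilibrates this enolisable centre to the isomer with the side chain cis to the angular methyl and away from the C7 ester branch (the preference shown by 17β side chains in steroids).

Step 11
Reactants: 18 tert-butyl (1R,7R,7aS)-1-[2-(chloromethyl)prop-2-en-1-yl]-7a-methyl-2-oxo-2,4,5,6,7,7a-hexahydro-1H-indene-7-carboxylate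
Product: 20 tert-butyl (1R,4S,7R,7aS)-1-[2-(chloromethyl)prop-2-en-1-yl]-4-hydroxy-7a-methyl-2-oxo-2,4,5,6,7,7a-hexahydro-1H-indene-7-carboxylate, via silyl dienol ether 19 (not isolated)
Conditions: TBSOTf, Et3N, CH2Cl2, −78 → 0 °C; then mCPBA, NaHCO3, CH2Cl2, −20 °C; 1 M HCl–THF work-up
Reagents that add atoms: 3-chloroperoxybenzoic acid, OOC(=O)c1cccc(Cl)c1
Why: Vinylogous Rubottom oxidation: soft enolisation removes a C4 hydrogen (C1 is now tertiary and hindered) to give the extended silyloxy diene, and the peracid attacks C4 axially on the face of the angular methyl, as in the 6β‑hydroxylation of steroidal 3,5‑dienol ethers, setting (4S).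

Step 12
Reactants: 21 (2R)-2-methylbutanoic acid
Product: 22 (2R)-2-methylbutan-1-ol
Conditions: LiAlH4, Et2O, 0 °C → rt
Reagents that add atoms: none
Why: Hydride reduction of the acid to the primary alcohol leaves the α‑stereocentre untouched.

Step 13
Reactants: 22 (2R)-2-methylbutan-1-ol; 23 2-(triphenyl-λ5-phosphanylidene)propanal
Product: 25 (2E,4R)-2,4-dimethylhex-2-enal, via (2R)-2-methylbutanal 24 (not isolated)
Conditions: (COCl)2, DMSO, i-Pr2NEt, CH2Cl2, −78 °C; then 23, −78 → 40 °C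
Reagents that add atoms: none
Why: Swern oxidation and in‑situ Wittig olefination with the stabilised formyl ylide give the (E)‑enal while the volatile, epimerisable aldehyde is never isolated.

Step 14
Reactants: 25 (2E,4R)-2,4-dimethylhex-2-enal; 26 triethyl phosphonoacetate
Product: 27 ethyl (2E,4E,6R)-4,6-dimethylocta-2,4-dienoate
Conditions: NaH, THF, 0 °C → rt
Reagents that add atoms: none
Why: Horner–Wadsworth–Emmons olefination gives the (2E)‑alkene and completes the dienoate.

Step 15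
Reactants: 27 ethyl (2E,4E,6R)-4,6-dimethylocta-2,4-dienoate
Product: 28 (2E,4E,6R)-4,6-dimethylocta-2,4-dienoic acid
Conditions: LiOH, THF–MeOH–H2O, rt; then 1 M HCl
Reagents that add atoms: lithium hydroxide, [Li+].[OH-]
Why: Saponification of the ethyl ester gives the acid without affecting the diene geometry or the remote stereocentre.

Step 16
Reactants: 20 tert-butyl (1R,4S,7R,7aS)-1-[2-(chloromethyl)prop-2-en-1-yl]-4-hydroxy-7a-methyl-2-oxo-2,4,5,6,7,7a-hexahydro-1H-indene-7-carboxylate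
Product: 29 tert-butyl (1R,4S,7R,7aS)-1-(2-formylprop-2-en-1-yl)-4-hydroxy-7a-methyl-2-oxo-2,4,5,6,7,7a-hexahydro-1H-indene-7-carboxylate
Conditions: 4-methylmorpholine 4-oxide (5 equiv), NaI (0.2 equiv), 4 Å MS, MeCN, 40 °C
Reagents that add atoms: 4-methylmorpholine 4-oxide, C[N+]1([O-])CCOCC1
Why: Kornblum/Ganem‑type oxidation of the allylic chloride by the amine N‑oxide gives the α‑substituted acrolein, and doing it before esterification keeps the allylic chloride away from DMAP while the mildly basic medium keeps C1 under thermodynamic control.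

Step 17
Reactants: 29 tert-butyl (1R,4S,7R,7aS)-1-(2-formylprop-2-en-1-yl)-4-hydroxy-7a-methyl-2-oxo-2,4,5,6,7,7a-hexahydro-1H-indene-7-carboxylate; 28 (2E,4E,6R)-4,6-dimethylocta-2,4-dienoic acid
Product: 31 tert-butyl (1R,4S,7R,7aS)-4-{[(2E,4E,6R)-4,6-dimethylocta-2,4-dienoyl]oxy}-1-(2-formylprop-2-en-1-yl)-7a-methyl-2-oxo-2,4,5,6,7,7a-hexahydro-1H-indene-7-carboxylate, via mixed anhydride 30 (not isolated)
Conditions: 28, 2,4,6-trichlorobenzoyl chloride, Et3N, toluene, rt; then 29, DMAP, toluene, rt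
Reagents that add atoms: none
Why: Yamaguchi esterification acylates the hindered axial allylic alcohol with retention at C4; the α‑substituted enal cannot undergo amine‑catalysed self‑coupling.

Step 18
Reactants: 31 tert-butyl (1R,4S,7R,7aS)-4-{[(2E,4E,6R)-4,6-dimethylocta-2,4-dienoyl]oxy}-1-(2-formylprop-2-en-1-yl)-7a-methyl-2-oxo-2,4,5,6,7,7a-hexahydro-1H-indene-7-carboxylate
Product: 32 (1R,4S,7R,7aS)-4-{[(2E,4E,6R)-4,6-dimethylocta-2,4-dienoyl]oxy}-1-(2-formylprop-2-en-1-yl)-7a-methyl-2-oxo-2,4,5,6,7,7a-hexahydro-1H-indene-7-carboxylic acid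
Conditions: TFA–CH2Cl2 (1:4), 0 °C → rt
Reagents that add atoms: none
Why: Acidolysis of the tert‑butyl ester (loss of isobutene) frees the carboxylic acid under conditions that the dienoate, the enal and the γ‑acyloxy enone tolerate.

## Compound list

1 | methyl (2R)-2-hydroxypropanoate | C[C@@H](O)C(=O)OC | starting material
2 | methyl (2R)-2-[(tert-butyldimethylsilyl)oxy]propanoate | C[C@@H](O[Si](C)(C)C(C)(C)C)C(=O)OC | intermediate
3 | 3-(triphenyl-λ5-phosphanylidene)butan-2-one | CC(=O)C(C)=P(c1ccccc1)(c1ccccc1)c1ccccc1 | starting material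
4 | (2R)-2-[(tert-butyldimethylsilyl)oxy]propanal | C[C@@H](O[Si](C)(C)C(C)(C)C)C=O | intermediate
5 | (3E,5R)-5-[(tert-butyldimethylsilyl)oxy]-3-methylhex-3-en-2-one | CC(=O)/C(C)=C/[C@@H](C)O[Si](C)(C)C(C)(C)C | intermediate
6 | (3E,5R)-5-hydroxy-3-methylhex-3-en-2-one | CC(=O)/C(C)=C/[C@@H](C)O | intermediate
7 | 4-chlorobutanoyl chloride | O=C(Cl)CCCCl | starting material
8 | (2R,3E)-4-methyl-5-oxohex-3-en-2-yl 4-chlorobutanoate | CC(=O)/C(C)=C/[C@@H](C)OC(=O)CCCCl | intermediate
9 | {[(1Z)-4-chloro-1-{[(2R,3E)-4-methyl-5-[(trimethylsilyl)oxy]hexa-3,5-dien-2-yl]oxy}but-1-en-1-yl]oxy}trimethylsilane | ClCC/C=C(\O[Si](C)(C)C)O[C@H](C)/C=C(\C)C(=C)O[Si](C)(C)C | intermediate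
10 | trimethylsilyl (2R,3S,4E)-2-(2-chloroethyl)-3-methyl-3-{1-[(trimethylsilyl)oxy]ethenyl}hex-4-enoate | C/C=C/[C@](C)(C(=C)O[Si](C)(C)C)[C@@H](CCCl)C(=O)O[Si](C)(C)C | intermediate
11 | (2R,3S,4E)-3-acetyl-2-(2-chloroethyl)-3-methylhex-4-enoic acid | C/C=C/[C@](C)(C(C)=O)[C@@H](CCCl)C(=O)O | intermediate
12 | tert-butyl (2R,3S,4E)-3-acetyl-2-(2-chloroethyl)-3-methylhex-4-enoate | C/C=C/[C@](C)(C(C)=O)[C@@H](CCCl)C(=O)OC(C)(C)C | intermediate
13 | tert-butyl (1R,2S)-2-methyl-3-oxo-2-[(1E)-prop-1-en-1-yl]cyclohexane-1-carboxylate | C/C=C/[C@]1(C)C(=O)CCC[C@H]1C(=O)OC(C)(C)C | intermediate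
14 | tert-butyl (1R,2S)-2-methyl-3-oxo-2-(2-oxopropyl)cyclohexane-1-carboxylate | CC(=O)C[C@]1(C)C(=O)CCC[C@H]1C(=O)OC(C)(C)C | intermediate
15 | tert-butyl (7R,7aS)-7a-methyl-2-oxo-2,4,5,6,7,7a-hexahydro-1H-indene-7-carboxylate | C1C(=O)C=C2CCC[C@@H](C(=O)OC(C)(C)C)[C@@]21C | intermediate
16 | 3-chloro-2-(chloromethyl)prop-1-ene | C=C(CCl)CCl | starting material
17 | tert-butyl (1S,7R,7aS)-1-[2-(chloromethyl)prop-2-en-1-yl]-7a-methyl-2-oxo-2,4,5,6,7,7a-hexahydro-1H-indene-7-carboxylate | C=C(CCl)C[C@@H]1C(=O)C=C2CCC[C@@H](C(=O)OC(C)(C)C)[C@@]21C | intermediate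
18 | tert-butyl (1R,7R,7aS)-1-[2-(chloromethyl)prop-2-en-1-yl]-7a-methyl-2-oxo-2,4,5,6,7,7a-hexahydro-1H-indene-7-carboxylate | C=C(CCl)C[C@H]1C(=O)C=C2CCC[C@@H](C(=O)OC(C)(C)C)[C@@]21C | intermediate
19 | tert-butyl (1R,7R,7aS)-2-[(tert-butyldimethylsilyl)oxy]-1-[2-(chloromethyl)prop-2-en-1-yl]-7a-methyl-5,6,7,7a-tetrahydro-1H-indene-7-carboxylate | C=C(CCl)C[C@H]1C(O[Si](C)(C)C(C)(C)C)=CC2=CCC[C@@H](C(=O)OC(C)(C)C)[C@@]21C | intermediate
20 | tert-butyl (1R,4S,7R,7aS)-1-[2-(chloromethyl)prop-2-en-1-yl]-4-hydroxy-7a-methyl-2-oxo-2,4,5,6,7,7a-hexahydro-1H-indene-7-carboxylate | C=C(CCl)C[C@H]1C(=O)C=C2[C@@H](O)CC[C@@H](C(=O)OC(C)(C)C)[C@@]21C | intermediate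
21 | (2R)-2-methylbutanoic acid | CC[C@@H](C)C(=O)O | starting material
22 | (2R)-2-methylbutan-1-ol | CC[C@@H](C)CO | intermediate
23 | 2-(triphenyl-λ5-phosphanylidene)propanal | CC(C=O)=P(c1ccccc1)(c1ccccc1)c1ccccc1 | starting material
24 | (2R)-2-methylbutanal | CC[C@@H](C)C=O | intermediate
25 | (2E,4R)-2,4-dimethylhex-2-enal | CC[C@@H](C)/C=C(\C)C=O | intermediate
26 | triethyl phosphonoacetate | CCOC(=O)CP(=O)(OCC)OCC | starting material
27 | ethyl (2E,4E,6R)-4,6-dimethylocta-2,4-dienoate | CCOC(=O)/C=C/C(C)=C/[C@H](C)CC | intermediate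
28 | (2E,4E,6R)-4,6-dimethylocta-2,4-dienoic acid | OC(=O)/C=C/C(C)=C/[C@H](C)CC | intermediate
29 | tert-butyl (1R,4S,7R,7aS)-1-(2-formylprop-2-en-1-yl)-4-hydroxy-7a-methyl-2-oxo-2,4,5,6,7,7a-hexahydro-1H-indene-7-carboxylate | C=C(C=O)C[C@H]1C(=O)C=C2[C@@H](O)CC[C@@H](C(=O)OC(C)(C)C)[C@@]21C | intermediate
30 | (2E,4E,6R)-4,6-dimethylocta-2,4-dienoic 2,4,6-trichlorobenzoic anhydride | O=C(OC(=O)/C=C/C(C)=C/[C@H](C)CC)c1c(Cl)cc(Cl)cc1Cl | intermediate
31 | tert-butyl (1R,4S,7R,7aS)-4-{[(2E,4E,6R)-4,6-dimethylocta-2,4-dienoyl]oxy}-1-(2-formylprop-2-en-1-yl)-7a-methyl-2-oxo-2,4,5,6,7,7a-hexahydro-1H-indene-7-carboxylate | C=C(C=O)C[C@H]1C(=O)C=C2[C@@H](OC(=O)/C=C/C(C)=C/[C@H](C)CC)CC[C@@H](C(=O)OC(C)(C)C)[C@@]21C | intermediate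
32 | (1R,4S,7R,7aS)-4-{[(2E,4E,6R)-4,6-dimethylocta-2,4-dienoyl]oxy}-1-(2-formylprop-2-en-1-yl)-7a-methyl-2-oxo-2,4,5,6,7,7a-hexahydro-1H-indene-7-carboxylic acid | C=C(C=O)C[C@H]1C(=O)C=C2[C@@H](OC(=O)/C=C/C(C)=C/[C@H](C)CC)CC[C@@H](C(=O)O)[C@@]21C | target

## Step count and risks

Total step count: 18. Longest linear sequence: 14 (steps 1–11, then 16–18); the side chain (steps 12–15) joins at step 17.

Most likely to fail, first: step 5. The methyl ketone and the γ‑hydrogen of 8 compete for base, the chlorobutanoate enolate can close to a cyclopropane, and the (Z)‑ketene acetal ratio limits selectivity at the carboxyl‑bearing carbon. The fallback sets out from 2 and comes back at 12, carrying the ketone as a Weinreb amide through the rearrangement. 2 is reduced to 4 as before and olefinated with N‑methoxy‑N‑methyl‑2‑(triphenyl‑λ5‑phosphanylidene)propanamide to the silyl‑protected Weinreb enamide F1. HF·pyridine gives the allylic alcohol F2, and 7 with pyridine gives the chlorobutanoate F3. LiN(i‑Pr)2 (1.1 equiv) and Me3SiCl in THF–DMPU give the (Z)‑silyl ketene acetal F4, which rearranges to the silyl ester F5 and, after acidic work‑up, the amido acid F6. tert‑Butyl trichloroacetimidate gives the tert‑butyl ester F7, and MeLi (THF, −78 °C) adds once to the Weinreb amide to return methyl ketone 12.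

Second: step 8. Internal alkenes are slow in Wacker oxidations and the oxygen could end up on the carbon next to the quaternary centre. The fallback sets out from 13 and comes back at 14, fixing the regiochemistry by a halohydrin instead. N‑Bromosuccinimide in wet DMSO gives the bromohydrin F8, because water opens the bromonium ion at the carbon remote from the neopentyl position. Bu3SnH with AIBN (toluene, 80 °C) removes the bromine to give the secondary alcohol F9, and Dess–Martin periodinane oxidises it to diketone 14.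

Third: step 11. Silylation may occur towards C1 instead of C4, and the peracid may attack anti to the angular methyl.

Further compounds

F1 | step 5 | (2E,4R)-4-[(tert-butyldimethylsilyl)oxy]-N-methoxy-N,2-dimethylpent-2-enamide | CON(C)C(=O)/C(C)=C/[C@@H](C)O[Si](C)(C)C(C)(C)C
F2 | step 5 | (2E,4R)-4-hydroxy-N-methoxy-N,2-dimethylpent-2-enamide | CON(C)C(=O)/C(C)=C/[C@@H](C)O
F3 | step 5 | (2R,3E)-5-[methoxy(methyl)amino]-4-methyl-5-oxopent-3-en-2-yl 4-chlorobutanoate | CON(C)C(=O)/C(C)=C/[C@@H](C)OC(=O)CCCCl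
F4 | step 5 | (2E,4R)-4-{[(1Z)-4-chloro-1-[(trimethylsilyl)oxy]but-1-en-1-yl]oxy}-N-methoxy-N,2-dimethylpent-2-enamide | ClCC/C=C(\O[Si](C)(C)C)O[C@H](C)/C=C(\C)C(=O)N(C)OC
F5 | step 5 | trimethylsilyl (2R,3S,4E)-2-(2-chloroethyl)-3-[methoxy(methyl)carbamoyl]-3-methylhex-4-enoate | C/C=C/[C@](C)(C(=O)N(C)OC)[C@@H](CCCl)C(=O)O[Si](C)(C)C
F6 | step 5 | (2R,3S,4E)-2-(2-chloroethyl)-3-[methoxy(methyl)carbamoyl]-3-methylhex-4-enoic acid | C/C=C/[C@](C)(C(=O)N(C)OC)[C@@H](CCCl)C(=O)O
F7 | step 5 | tert-butyl (2R,3S,4E)-2-(2-chloroethyl)-3-[methoxy(methyl)carbamoyl]-3-methylhex-4-enoate | C/C=C/[C@](C)(C(=O)N(C)OC)[C@@H](CCCl)C(=O)OC(C)(C)C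
F8 | step 8 | tert-butyl (1R,2S)-2-(1-bromo-2-hydroxypropyl)-2-methyl-3-oxocyclohexane-1-carboxylate (mixture at the two new centres) | CC(O)C(Br)[C@]1(C)C(=O)CCC[C@H]1C(=O)OC(C)(C)C
F9 | step 8 | tert-butyl (1R,2S)-2-(2-hydroxypropyl)-2-methyl-3-oxocyclohexane-1-carboxylate (mixture at the carbinol centre) | CC(O)C[C@]1(C)C(=O)CCC[C@H]1C(=O)OC(C)(C)C
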